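**Plan**

- Retrosynthetic cuts, in order: the ring bond O–C7 of the tetrahydrofuran (back to an acyclic triol), then C7–C8 (aldol) and C7'–C8' (conjugate addition), the last two made in one flask.
- Enabling feature: the chain C9–C8–C8'–C9' carries oxygen at both ends, so it can be folded into a γ-alkoxybutenolide with C8' as the electrophilic β-carbon and C8 as the enolate carbon. The benzylic carbon C7' can be umpoled as an aryl-dithiane anion. The para-hydroxyl of the aryl ring on C7 lets C7 ionise to a p-quinone methide.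
- Forward: one silylated syringaldehyde serves both as dithiane nucleophile and as aldehyde electrophile. A three-component union on a menthyloxybutenolide gives the whole carbon skeleton with a temporary lactone ring. Desulfurisation, hydride opening of the lactone acetal (auxiliary leaves) and desilylation follow, and the tetrahydrofuran ring is closed last.
- Stereochemistry: C8' from addition anti to the menthyloxy group (auxiliary from (−)-menthol); C8 from aldol anti to the new C8' substituent; C7 from stereoconvergent closure of both carbinol epimers through the planar quinone methide to the 7,8-trans ring.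

Key step: step 3

Remark on the chemistry: the (5R)-5-menthyloxybutenolide derived from (−)-menthol is taken as a commercial reagent. The carbinol carbon C7 formed in the key step is carried as a mixture of both epimers until the last step and is left undefined in the SMILES of those compounds.

**Route**

Step 1
Reactants: 1 syringaldehyde (4-hydroxy-3,5-dimethoxybenzaldehyde)
Product: 2 3,5-dimethoxy-4-(triisopropylsilyloxy)benzaldehyde
Conditions: TIPSCl, imidazole, DMAP (cat.), DMF, rt → 40 °C
Reagents that add atoms: triisopropylsilyl chloride (TIPSCl), CC(C)[Si](Cl)(C(C)C)C(C)C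
Why: O-silylation of a phenol gives a bulky aryl silyl ether that should withstand n-BuLi, Raney Ni and LiAlH4 and can later be removed with fluoride, without acid and without hydrogenolysis.

Step 2
Reactants: 2 3,5-dimethoxy-4-(triisopropylsilyloxy)benzaldehyde
Product: 3 2-[3,5-dimethoxy-4-(triisopropylsilyloxy)phenyl]-1,3-dithiane
Conditions: HS(CH2)3SH, BF3·OEt2 (cat.), CH2Cl2, 0 °C
Reagents that add atoms: propane-1,3-dithiol, SCCCS
Why: Lewis-acid-catalysed dithioacetalisation of an aryl aldehyde (dithiane formation for Corey–Seebach umpolung) makes the future benzylic carbon C7' acidic, and the short exposure to catalytic acid at 0 °C should leave the aryl silyl ether intact.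

Step 3
Reactants: 3 2-[3,5-dimethoxy-4-(triisopropylsilyloxy)phenyl]-1,3-dithiane; 4 (5R)-5-[(1R,2S,5R)-menthyloxy]furan-2(5H)-one; 2 3,5-dimethoxy-4-(triisopropylsilyloxy)benzaldehyde
Product: 7 (3S,4R,5R)-3-{hydroxy[3,5-dimethoxy-4-(triisopropylsilyloxy)phenyl]methyl}-4-{2-[3,5-dimethoxy-4-(triisopropylsilyloxy)phenyl]-1,3-dithian-2-yl}-5-[(1R,2S,5R)-menthyloxy]dihydrofuran-2(3H)-one as a mixture of both epimers at the carbinol carbon C7, via lithiated dithiane 5 (not isolated), via lithium enolate 6 (not isolated)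
Conditions: n-BuLi, THF, −78 → −20 °C; 4, −78 °C; 2, −78 °C; AcOH, −78 °C
Reagents that add atoms: none
Why: The soft, sulfur-stabilised benzylic anion 5 adds in 1,4-fashion to C4 of butenolide 4, which forms the C7'–C8' bond, and the lactone lithium enolate 6 so formed is captured at C3 by the non-enolisable aldehyde 2 in an aldol addition (C7–C8 bond), so that the complete carbon skeleton and the C7 oxygen should arise in one flask. The closest known reaction type is the tandem conjugate addition–aldol reaction of lithiated aryl dithioacetals with butenolides and γ-alkoxybutenolides that is established in lignan lactone synthesis. No ring is closed in this step; the lactone ring of 4 is a temporary ring that holds C9–C8–C8'–C9' as a cyclic enoate and is opened in step 5. C8' (R) is set by attack anti to the menthyloxy group on the neighbouring acetal carbon C5, C8 is set by approach of the aldehyde anti to the bulky dithianyl group at C4 (3,4-trans), and the carbinol carbon C7 is not controlled and need not be, because step 7 funnels both epimers. The step needs 1,4- over 1,2-addition, which the delocalised dithianyl anion and the unhindered β-carbon of 4 should secure, and C–C bond formation over proton transfer to 6, which the absence of α-hydrogens in 2 and the low temperature should secure.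

Step 4
Reactants: 7 aldol adduct (dithiane)
Product: 8 (3S,4R,5R)-4-[3,5-dimethoxy-4-(triisopropylsilyloxy)benzyl]-3-{hydroxy[3,5-dimethoxy-4-(triisopropylsilyloxy)phenyl]methyl}-5-[(1R,2S,5R)-menthyloxy]dihydrofuran-2(3H)-one (both C7 epimers)
Conditions: Raney Ni (W-2 grade, washed neutral), EtOH–THF, rt
Reagents that add atoms: none
Why: Reductive desulfurisation of a dithioacetal with Raney Ni converts C7' into the benzylic CH2 of the target, and on neutral catalyst at room temperature the lactone acetal, the silyl ethers and the benzylic hydroxyl should be retained, as in related dithiane–butenolide aldol adducts.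

Step 5
Reactants: 8 desulfurised lactone acetal
Product: 9 (2R,3R)-2-{hydroxy[3,5-dimethoxy-4-(triisopropylsilyloxy)phenyl]methyl}-3-[3,5-dimethoxy-4-(triisopropylsilyloxy)benzyl]butane-1,4-diol (both C7 epimers)
Conditions: LiAlH4, THF, 0 °C → rt; aq. NaOH work-up
Reagents that add atoms: none
Why: Hydride reduction of the lactone carbonyl (C9) and of the aldehyde released from the acyl acetal on ring opening (C9') should give both primary alcohols and liberate the menthol auxiliary, and C8 and C8' cannot epimerise once the carbonyl group is gone.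

Step 6
Reactants: 9 bis-silyl triol
Product: 10 (2R,3R)-2-[hydroxy(4-hydroxy-3,5-dimethoxyphenyl)methyl]-3-(4-hydroxy-3,5-dimethoxybenzyl)butane-1,4-diol (both C7 epimers)
Conditions: TBAF, AcOH, THF, 0 °C
Reagents that add atoms: none
Why: Fluoride-mediated cleavage of aryl silyl ethers, buffered with acetic acid, should free both phenols under conditions that neither ionise C7 nor reduce the benzylic C–O bond.

Step 7
Reactants: 10 bisphenol triol
Product: 12 (+)-(7S,8R,8'R)-5,5'-dimethoxylariciresinol, via p-quinone methide 11 (not isolated)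
Conditions: CSA (10 mol %), MeCN–CH2Cl2, 0 °C → rt, short reaction time; NaHCO3 quench
Reagents that add atoms: none
Why: Acid-catalysed dehydration of the 4-hydroxybenzylic alcohol should give the (protonated) p-quinone methide 11, which is captured by the C9' hydroxyl in a 5-exo oxa-1,6-addition (the C9 hydroxyl could only form an oxetane), so that both C7 epimers converge and the aryl group settles trans to the C8 hydroxymethyl group (7S), the less crowded and more stable arrangement, as in acid-mediated closures of related lariciresinol-type triols.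

**Compound list**

1 | syringaldehyde (4-hydroxy-3,5-dimethoxybenzaldehyde) | COc1cc(C=O)cc(OC)c1O | starting material
2 | 3,5-dimethoxy-4-(triisopropylsilyloxy)benzaldehyde | COc1cc(C=O)cc(OC)c1O[Si](C(C)C)(C(C)C)C(C)C | intermediate
3 | 2-[3,5-dimethoxy-4-(triisopropylsilyloxy)phenyl]-1,3-dithiane | COc1cc(C2SCCCS2)cc(OC)c1O[Si](C(C)C)(C(C)C)C(C)C | intermediate
4 | (5R)-5-[(1R,2S,5R)-menthyloxy]furan-2(5H)-one | O=C1C=C[C@H](O[C@@H]2C[C@H](C)CC[C@H]2C(C)C)O1 | starting material
5 | 2-lithio-2-[3,5-dimethoxy-4-(triisopropylsilyloxy)phenyl]-1,3-dithiane | [Li]C1(c2cc(OC)c(O[Si](C(C)C)(C(C)C)C(C)C)c(OC)c2)SCCCS1 | intermediate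
6 | lithium (4R,5R)-4-{2-[3,5-dimethoxy-4-(triisopropylsilyloxy)phenyl]-1,3-dithian-2-yl}-5-[(1R,2S,5R)-menthyloxy]-4,5-dihydrofuran-2-olate | [Li]OC1=C[C@@H](C2(c3cc(OC)c(O[Si](C(C)C)(C(C)C)C(C)C)c(OC)c3)SCCCS2)[C@H](O[C@@H]4C[C@H](C)CC[C@H]4C(C)C)O1 | intermediate
7 | (3S,4R,5R)-3-{hydroxy[3,5-dimethoxy-4-(triisopropylsilyloxy)phenyl]methyl}-4-{2-[3,5-dimethoxy-4-(triisopropylsilyloxy)phenyl]-1,3-dithian-2-yl}-5-[(1R,2S,5R)-menthyloxy]dihydrofuran-2(3H)-one, both C7 epimers | COc1cc(C2([C@H]3[C@H](O[C@@H]4C[C@H](C)CC[C@H]4C(C)C)OC(=O)[C@@H]3C(O)c5cc(OC)c(O[Si](C(C)C)(C(C)C)C(C)C)c(OC)c5)SCCCS2)cc(OC)c1O[Si](C(C)C)(C(C)C)C(C)C | intermediate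
8 | (3S,4R,5R)-4-[3,5-dimethoxy-4-(triisopropylsilyloxy)benzyl]-3-{hydroxy[3,5-dimethoxy-4-(triisopropylsilyloxy)phenyl]methyl}-5-[(1R,2S,5R)-menthyloxy]dihydrofuran-2(3H)-one, both C7 epimers | COc1cc(C[C@H]2[C@H](O[C@@H]3C[C@H](C)CC[C@H]3C(C)C)OC(=O)[C@@H]2C(O)c4cc(OC)c(O[Si](C(C)C)(C(C)C)C(C)C)c(OC)c4)cc(OC)c1O[Si](C(C)C)(C(C)C)C(C)C | intermediate
9 | (2R,3R)-2-{hydroxy[3,5-dimethoxy-4-(triisopropylsilyloxy)phenyl]methyl}-3-[3,5-dimethoxy-4-(triisopropylsilyloxy)benzyl]butane-1,4-diol, both C7 epimers | COc1cc(C[C@@H](CO)[C@H](CO)C(O)c2cc(OC)c(O[Si](C(C)C)(C(C)C)C(C)C)c(OC)c2)cc(OC)c1O[Si](C(C)C)(C(C)C)C(C)C | intermediate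
10 | (2R,3R)-2-[hydroxy(4-hydroxy-3,5-dimethoxyphenyl)methyl]-3-(4-hydroxy-3,5-dimethoxybenzyl)butane-1,4-diol, both C7 epimers | COc1cc(C[C@@H](CO)[C@H](CO)C(O)c2cc(OC)c(O)c(OC)c2)cc(OC)c1O | intermediate
11 | p-quinone methide of 10 (2,6-dimethoxy-4-alkylidenecyclohexa-2,5-dienone with C7 as the exocyclic alkene carbon; C8 and C8' unchanged) | COC1=CC(=C[C@@H](CO)[C@H](CO)Cc2cc(OC)c(O)c(OC)c2)C=C(OC)C1=O | intermediate
12 | (+)-(7S,8R,8'R)-5,5'-dimethoxylariciresinol, 4-{[(3R,4R,5S)-5-(4-hydroxy-3,5-dimethoxyphenyl)-4-(hydroxymethyl)tetrahydrofuran-3-yl]methyl}-2,6-dimethoxyphenol | COc1cc(C[C@H]2CO[C@H](c3cc(OC)c(O)c(OC)c3)[C@H]2CO)cc(OC)c1O | target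

**Count**

Total step count: 7. Longest linear sequence: 7 steps (1 → 2 → 3 → 7 → 8 → 9 → 10 → 12).

**Steps most likely to fail**

Step 3. What may go wrong: the lithium enolate may be captured by the aldehyde only slowly or reversibly (retro-aldol on warming, proton transfer at the quench), so that the three-component union stalls at the conjugate adduct. The fallback reverses the roles, so that the C7'–C8' bond is made by C-benzylation of the enolate. It sets out from 2, 3 and 4 and comes back to the route at 9. Aldehyde 2 is reduced (NaBH4, MeOH, 0 °C) to [3,5-dimethoxy-4-(triisopropylsilyloxy)phenyl]methanol F1 and converted by an Appel reaction (CBr4, PPh3, CH2Cl2, 0 °C) into [4-(bromomethyl)-2,6-dimethoxyphenoxy]triisopropylsilane F2. Anion 5 is added to 4 as in step 3, and enolate 6 is alkylated with F2 (DMPU, −78 → −30 °C) anti to the dithianyl group. This should give the all-trans lactone (3R,4R,5R)-3-[3,5-dimethoxy-4-(triisopropylsilyloxy)benzyl]-4-{2-[3,5-dimethoxy-4-(triisopropylsilyloxy)phenyl]-1,3-dithian-2-yl}-5-[(1R,2S,5R)-menthyloxy]dihydrofuran-2(3H)-one F3, in which the dithiane carbon is now C7 and the new benzylic carbon is C7'. Dethioacetalisation (MeI, CaCO3, aq. MeCN, 40 °C) should give the ketone (3R,4R,5R)-4-[3,5-dimethoxy-4-(triisopropylsilyloxy)benzoyl]-3-[3,5-dimethoxy-4-(triisopropylsilyloxy)benzyl]-5-[(1R,2S,5R)-menthyloxy]dihydrofuran-2(3H)-one F4. LiAlH4 (THF, 0 °C) then reduces ketone, lactone and acetal together to triol 9 (both C7 epimers), which continues with steps 6 and 7.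

Step 4. What may go wrong: hydrogenolysis of the electron-rich benzylic C7–OH bond on the nickel surface together with the C–S bonds, or partial loss of silyl groups on a basic catalyst. The fallback removes sulfur before the benzylic alcohol exists. It sets out from 3 and 4 and comes back at 8. Anion 5 is added to 4 and the enolate is protonated with AcOH at −78 °C to give the conjugate adduct (4R,5R)-4-{2-[3,5-dimethoxy-4-(triisopropylsilyloxy)phenyl]-1,3-dithian-2-yl}-5-[(1R,2S,5R)-menthyloxy]dihydrofuran-2(3H)-one F5. Raney Ni (EtOH, rt → reflux) should give (4R,5R)-4-[3,5-dimethoxy-4-(triisopropylsilyloxy)benzyl]-5-[(1R,2S,5R)-menthyloxy]dihydrofuran-2(3H)-one F6. LDA (THF, −78 °C) regenerates the lactone enolate, which should add to aldehyde 2 anti to the benzyl group to give 8.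

Step 7. What may go wrong: the ionised C7 may be attacked by the electron-rich C2'/C6' positions of the other aryl ring (irreversible Friedel–Crafts closure to an aryltetralin), or the phenolic product may re-ionise and epimerise under the acid. The fallback closes the ring in the protected series, through a benzylic cation instead of the quinone methide, and ends with a fluoride step. It sets out from 9 and comes back at 12. Triol 9 is treated with BF3·OEt2 (CH2Cl2, −78 → −30 °C) to close the ring to the bis(triisopropylsilyl) ether of (7S,8R,8'R)-5,5'-dimethoxylariciresinol F7. This non-phenolic ether should not re-ionise at low temperature and can be purified by chromatography. Desilylation (TBAF, AcOH, THF, 0 °C) then gives 12, so that the free phenol never meets acid.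

**Further compounds**

F1 | step 3 | [3,5-dimethoxy-4-(triisopropylsilyloxy)phenyl]methanol | COc1cc(CO)cc(OC)c1O[Si](C(C)C)(C(C)C)C(C)C
F2 | step 3 | [4-(bromomethyl)-2,6-dimethoxyphenoxy]triisopropylsilane | COc1cc(CBr)cc(OC)c1O[Si](C(C)C)(C(C)C)C(C)C
F3 | step 3 | (3R,4R,5R)-3-[3,5-dimethoxy-4-(triisopropylsilyloxy)benzyl]-4-{2-[3,5-dimethoxy-4-(triisopropylsilyloxy)phenyl]-1,3-dithian-2-yl}-5-[(1R,2S,5R)-menthyloxy]dihydrofuran-2(3H)-one | COc1cc(C[C@H]2C(=O)O[C@@H](O[C@@H]3C[C@H](C)CC[C@H]3C(C)C)[C@@H]2C4(c5cc(OC)c(O[Si](C(C)C)(C(C)C)C(C)C)c(OC)c5)SCCCS4)cc(OC)c1O[Si](C(C)C)(C(C)C)C(C)C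
F4 | step 3 | (3R,4R,5R)-4-[3,5-dimethoxy-4-(triisopropylsilyloxy)benzoyl]-3-[3,5-dimethoxy-4-(triisopropylsilyloxy)benzyl]-5-[(1R,2S,5R)-menthyloxy]dihydrofuran-2(3H)-one | COc1cc(C[C@H]2C(=O)O[C@@H](O[C@@H]3C[C@H](C)CC[C@H]3C(C)C)[C@@H]2C(=O)c4cc(OC)c(O[Si](C(C)C)(C(C)C)C(C)C)c(OC)c4)cc(OC)c1O[Si](C(C)C)(C(C)C)C(C)C
F5 | step 4 | (4R,5R)-4-{2-[3,5-dimethoxy-4-(triisopropylsilyloxy)phenyl]-1,3-dithian-2-yl}-5-[(1R,2S,5R)-menthyloxy]dihydrofuran-2(3H)-one | COc1cc(C2([C@@H]3CC(=O)O[C@H]3O[C@@H]4C[C@H](C)CC[C@H]4C(C)C)SCCCS2)cc(OC)c1O[Si](C(C)C)(C(C)C)C(C)C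
F6 | step 4 | (4R,5R)-4-[3,5-dimethoxy-4-(triisopropylsilyloxy)benzyl]-5-[(1R,2S,5R)-menthyloxy]dihydrofuran-2(3H)-one | COc1cc(C[C@@H]2CC(=O)O[C@H]2O[C@@H]3C[C@H](C)CC[C@H]3C(C)C)cc(OC)c1O[Si](C(C)C)(C(C)C)C(C)C
F7 | step 7 | bis(triisopropylsilyl) ether of (7S,8R,8'R)-5,5'-dimethoxylariciresinol | COc1cc(C[C@H]2CO[C@H](c3cc(OC)c(O[Si](C(C)C)(C(C)C)C(C)C)c(OC)c3)[C@H]2CO)cc(OC)c1O[Si](C(C)C)(C(C)C)C(C)C
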